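**Plan**

- Retrosynthesis: the acetate is removed and the 12-membered ring is opened at C5–C6 (aldol of a C4 methyl ketone onto a C6 enal, C4=CH2 by later methylenation). C6 and the C8 methyl are taken off a C7≡C8 alkyne, the cyclohexene is opened at C11–C15, and the side chain is cut at C12–C13 from a tetramic acid.
- Enabling feature: the quaternary C15 (CMe2) joins C1 to C11, the β-carbon of the unsaturated γ-lactam (N–C18(=O)–C12=C11–C10). A tertiary C15 radical, made by hydrogen-atom transfer to an isopropenyl group, can therefore replace a bromine on C11 and close the cyclohexene C15–C1–C14–C13–C12–C11.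
- Forward order: γ-lactam (tetramic acid), chain attachment at C12, cyclohexene (step 8), E-enal at C6–C8, 12-membered ring (C5–C6), then C4 methylene and C6 acetate.
- Stereochemistry: C1 from (R)-limonene, C10 from D-propargylglycine, E-C7=C8 from syn-carboalumination, C6 from a CBS reduction.

Key step: step 8

Remarks:
- Atom numbers (C1–C18) are those of the target skeleton as used in the plan.
- N-Boc-D-propargylglycine is taken as the commercial form of D-propargylglycine.
- Tetramic acid 6 is drawn as the dione and 7 as the enol; both are tautomeric mixtures.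
- Compounds 19 and 20 are carried as mixtures of C6 epimers and are drawn without configuration at C6; the epimers converge at 21.
- The CIP label at C1 changes along the route (R in 2, S in 7–19, R in 20–23) only because substituent priorities change; its geometry is never touched.

**Route**

Step 1
Reactants: 1 (R)-(+)-limonene
Product: 2 (3R)-3-isopropenyl-6-oxoheptanal
Conditions: O3 (1.0 equiv, Sudan III end-point), CH2Cl2/MeOH, −78 °C; then Me2S, −78 °C → rt
Reagents that add atoms: ozone [O-][O+]=O
Why: Criegee ozonolysis with reductive work-up, in which the electron-richer trisubstituted ring alkene should take up the single equivalent of ozone before the 1,1-disubstituted isopropenyl group, and the stereocentre (the future C1) is not involved.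

Step 2
Reactants: 3 N-Boc-D-propargylglycine; 4 Meldrum's acid
Product: 6 tert-butyl (2R)-3,5-dioxo-2-(prop-2-yn-1-yl)pyrrolidine-1-carboxylate (N-Boc tetramic acid), via acyl Meldrum's adduct 5 (not isolated)
Conditions: DCC, DMAP, CH2Cl2, 0 °C → rt; filter, aq. KHSO4 wash; then EtOAc, reflux
Reagents that add atoms: none
Why: Carbodiimide/DMAP C-acylation of Meldrum's acid followed by thermal fragmentation to an acylketene that the carbamate nitrogen captures, the standard tetramic acid synthesis from Boc-amino acids, which should keep the α-stereocentre (the future C10).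

Step 3
Reactants: 6 N-Boc tetramic acid; 2 (3R)-3-isopropenyl-6-oxoheptanal
Product: 7 tert-butyl (2R)-3-hydroxy-4-[(3S)-3-isopropenyl-6-oxoheptyl]-5-oxo-2-(prop-2-yn-1-yl)-2,5-dihydro-1H-pyrrole-1-carboxylate
Conditions: Hantzsch ester (1.1 equiv), L-proline (10 mol%), CH2Cl2, rt, slow addition of 2
Reagents that add atoms: none
Why: Three-component reductive alkylation (Knoevenagel condensation, then Hantzsch-ester conjugate reduction), in which only the aldehyde of 2 should condense with the acidic C3–H2 of the tetramic acid at room temperature and the alkylidene is reduced before a second tetramic acid can add, forming C12–C13 without touching either stereocentre.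

Step 4
Reactants: 7 3-alkyl tetramic acid
Product: 8 tert-butyl (2R)-3-bromo-4-[(3S)-3-isopropenyl-6-oxoheptyl]-5-oxo-2-(prop-2-yn-1-yl)-2,5-dihydro-1H-pyrrole-1-carboxylate
Conditions: (COBr)2 (1.3 equiv), DMF (3 equiv), CH2Cl2, 0 °C; aq. NaHCO3
Reagents that add atoms: oxalyl bromide O=C(Br)C(=O)Br
Why: Vilsmeier-type enol-to-halide exchange, in which the bromoiminium salt activates the C11 enol oxygen and bromide adds to C11 with expulsion of DMF (vinylogous acyl substitution), as in the conversion of tetronic and tetramic acids into 4-bromo derivatives, with excess DMF buffering the acid.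

Step 5
Reactants: 8 N-Boc bromo pyrrolinone
Product: 9 (5R)-4-bromo-3-[(3S)-3-isopropenyl-6-oxoheptyl]-5-(prop-2-yn-1-yl)-1,5-dihydro-2H-pyrrol-2-one
Conditions: Mg(ClO4)2 (20 mol%), MeCN, 50 °C
Reagents that add atoms: none
Why: Lewis-acid-mediated cleavage of an imide-type Boc group (magnesium chelation of the N-acyl carbamate, loss of isobutene and CO2) under non-protic conditions that should spare the isopropenyl group, and the resulting N–H lactam no longer has an acidic C10–H.

Step 6
Reactants: 9 bromo pyrrolinone ketone
Product: 10 (5R)-4-bromo-3-[(3S)-3-isopropenyl-5-(2-methyl-1,3-dioxolan-2-yl)pentyl]-5-(prop-2-yn-1-yl)-1,5-dihydro-2H-pyrrol-2-one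
Conditions: ethylene glycol (5 equiv), PPTS (10 mol%), benzene, reflux (Dean–Stark)
Reagents that add atoms: ethylene glycol OCCO
Why: Acid-catalysed ketalisation with azeotropic removal of water masks the C4 methyl ketone for the later organoaluminium step, and PPTS is mild enough for the isopropenyl group, as in ketalisations of isopropenyl-bearing terpene ketones.

Step 7
Reactants: 10 bromo pyrrolinone ketal
Product: 12 (5R)-4-bromo-3-[(3S)-3-isopropenyl-5-(2-methyl-1,3-dioxolan-2-yl)pentyl]-5-[3-(trimethylsilyl)prop-2-yn-1-yl]-1,5-dihydro-2H-pyrrol-2-one, via N-silyl lactam 11 (not isolated)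
Conditions: LiHMDS (2.3 equiv), THF, −78 °C; TMSCl (2.5 equiv), −78 → 0 °C; aq. NH4Cl
Reagents that add atoms: chlorotrimethylsilane C[Si](C)(C)Cl
Why: Acetylide C-silylation through the N,C-dianion (amidate first, then acetylide), with the N–Si bond hydrolysed on work-up and the amidate charge keeping C10–H non-acidic so that the stereocentre is safe.

Step 8
Reactants: 12 bromo pyrrolinone with isopropenyl ketal chain and silylpropargyl group
Product: 13 (3R,5S)-4,4-dimethyl-5-[2-(2-methyl-1,3-dioxolan-2-yl)ethyl]-3-[3-(trimethylsilyl)prop-2-yn-1-yl]-2,3,4,5,6,7-hexahydro-1H-isoindol-1-one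
Conditions: Fe(acac)3 (30 mol%), PhSiH3 (2.5 equiv, slow addition), Na2HPO4 (2 equiv), EtOH/ethylene glycol (5:1), 60 °C, 0.01 M
Reagents that add atoms: none
Why: Proposed new method: the iron(III) hydride formed from Fe(acac)3 and PhSiH3 transfers a hydrogen atom to the terminal carbon of the isopropenyl group to give the tertiary C15 radical, which adds to C11 of the bromo pyrrolinone; the α-carbonyl radical at C12 then loses the β-bromine (as a bromine atom taken up by iron(II), or as bromide after reduction to the enolate), which restores C11=C12 and returns iron(III). The closest known reactions are iron-hydride reductive olefin coupling (Giese-type 6-endo cyclisations of alkenes onto unsaturated carbonyls tethered through the α-carbon) and radical addition–β-elimination on β-halo or β-sulfonyl acceptors, merged here on a β-bromo lactam. The cyclohexene closes 6-endo-trig (C15 radical onto C12=C11; ring C15–C1–C14–C13–C12–C11). No stereocentre is created, since C11 and C12 end sp2 and C15 carries two methyl groups, and C1 and C10 are spectators. The step needs chemoselective hydrogen-atom transfer, expected because the silylalkyne and the electron-poor tetrasubstituted bromo-alkene do not accept hydrogen from the metal hydride, and 6-endo rather than 5-exo attack, expected from the polarity match of the nucleophilic tertiary radical with the β-carbon and from the fully substituted α-carbon C12, whose attack would give an unstabilised radical and two adjacent quaternary carbons. Slow silane addition at high dilution should limit simple reduction of the radical, and the phosphate buffer protects the dioxolane from the acid released.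

Step 9
Reactants: 13 silylalkyne bicyclic lactam
Product: 14 (3R,5S)-4,4-dimethyl-5-[2-(2-methyl-1,3-dioxolan-2-yl)ethyl]-3-(prop-2-yn-1-yl)-2,3,4,5,6,7-hexahydro-1H-isoindol-1-one
Conditions: K2CO3 (0.2 equiv), MeOH, rt
Reagents that add atoms: none
Why: Base-catalysed methanolysis of the C(sp)–Si bond (protodesilylation of a trimethylsilylalkyne), which should not affect the ketal or the lactam.

Step 10
Reactants: 14 terminal alkyne
Product: 17 (3R,5S)-3-[(2E)-4-hydroxy-2-methylbut-2-en-1-yl]-4,4-dimethyl-5-(3-oxobutyl)-2,3,4,5,6,7-hexahydro-1H-isoindol-1-one, via alkenylalane 15 (not isolated), via ketal allylic alcohol 16 (not isolated)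
Conditions: Me3Al (5 equiv), Cp2ZrCl2 (1 equiv), H2O (1.5 equiv), CH2Cl2, −30 → 0 °C; evaporate; n-BuLi (1.1 equiv), THF, −78 °C, then (CH2O)n, → rt; then 1 M HCl, THF, rt
Reagents that add atoms: trimethylaluminium C[Al](C)C; formaldehyde (from paraformaldehyde) C=O
Why: Zirconium-catalysed (Negishi) carboalumination adds methyl and aluminium syn across the terminal alkyne with methyl on the internal carbon C8, so C7=C8 forms E (the N–H being metalated first, as with homopropargylic alcohols), the derived alanate adds to formaldehyde with retention to install C6, and the acid work-up hydrolyses the dioxolane.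

Step 11
Reactants: 17 keto allylic alcohol
Product: 18 (3R,5S)-4,4-dimethyl-3-[(2E)-2-methyl-4-oxobut-2-en-1-yl]-5-(3-oxobutyl)-2,3,4,5,6,7-hexahydro-1H-isoindol-1-one
Conditions: MnO2 (excess), CH2Cl2, rt
Reagents that add atoms: none
Why: Manganese dioxide oxidation is selective for the allylic carbinol, leaves the methyl ketone alone and should not isomerise the E-enal.

Step 12
Reactants: 18 keto enal
Product: 19 macrocyclic β-hydroxy ketone (C4 ketone, C6 hydroxyl, 7E, both C6 epimers)
Conditions: LiHMDS (2.3 equiv), THF, −78 °C, slow addition of 18 to 0.001 M; AcOH quench at −78 °C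
Reagents that add atoms: none
Why: Intramolecular aldol addition (macroaldolisation) under kinetic control, in which the first equivalent of base forms the lactam amidate, the second deprotonates the less hindered methyl group (C5), and the enolate adds 1,2 to the enal at high dilution to close the 12-membered ring; C6 is not controlled here and is reset in steps 14 and 15.

Step 13
Reactants: 19 macrocyclic β-hydroxy ketone
Product: 20 6-O-deacetylcespitulactam E as a mixture with its C6 epimer
Conditions: Zn, CH2Br2, TiCl4 (pre-formed reagent), THF/CH2Cl2, 0 °C → rt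
Reagents that add atoms: dibromomethane BrCBr
Why: Takai–Lombardo methylenation is non-basic, so the β-hydroxy ketone should be converted to the C4 exo-methylene without retro-aldol cleavage or β-elimination, and the reagent does not attack the lactam carbonyl.

Step 14
Reactants: 20 C6-epimeric allylic alcohols
Product: 21 6-oxo macrocycle (C6 ketone conjugated to C7=C8, C4 exo-methylene)
Conditions: Dess–Martin periodinane, pyridine, CH2Cl2, 0 °C
Reagents that add atoms: none
Why: Dess–Martin oxidation under buffered, non-enolising conditions converges both C6 epimers on one enone and should leave the β,γ-exo-methylene out of conjugation.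

Step 15
Reactants: 21 macrocyclic enone
Product: 22 (6S)-6-O-deacetylcespitulactam E
Conditions: (R)-CBS oxazaborolidine (B-n-butyl, 0.5 equiv), catecholborane (3 equiv), toluene, −78 °C; then MeOH
Reagents that add atoms: none
Why: Corey–Bakshi–Shibata reduction, in which the (R)-oxazaborolidine binds the ketone with the alkenyl residue (C7=C8) as the large group and the C5 methylene as the small one and should deliver hydride to the face that gives the (6S)-alcohol, while catecholborane does not hydroborate the alkenes at −78 °C.

Step 16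
Reactants: 22 (6S)-allylic alcohol
Product: 23 cespitulactam E
Conditions: Ac2O, pyridine, DMAP (cat.), CH2Cl2, 0 °C → rt
Reagents that add atoms: acetic anhydride CC(=O)OC(C)=O
Why: DMAP-catalysed O-acylation of the secondary allylic alcohol proceeds with retention at C6, and the conjugated lactam N–H should not be acylated under these mild conditions.

**Compound list**

1 | (R)-(+)-limonene | CC1=CC[C@@H](CC1)C(C)=C | starting material
2 | (3R)-3-isopropenyl-6-oxoheptanal | CC(=O)CC[C@H](CC=O)C(C)=C | intermediate
3 | N-Boc-D-propargylglycine, (2R)-2-(tert-butoxycarbonylamino)pent-4-ynoic acid | CC(C)(C)OC(=O)N[C@H](CC#C)C(=O)O | starting material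
4 | Meldrum's acid (2,2-dimethyl-1,3-dioxane-4,6-dione) | CC1(C)OC(=O)CC(=O)O1 | starting material
5 | acyl Meldrum's adduct, 5-[(2R)-2-(tert-butoxycarbonylamino)-1-hydroxypent-4-yn-1-ylidene]-2,2-dimethyl-1,3-dioxane-4,6-dione | CC(C)(C)OC(=O)N[C@H](CC#C)C(O)=C1C(=O)OC(C)(C)OC1=O | intermediate
6 | tert-butyl (2R)-3,5-dioxo-2-(prop-2-yn-1-yl)pyrrolidine-1-carboxylate (N-Boc tetramic acid) | O=C1N(C(=O)OC(C)(C)C)[C@H](CC#C)C(=O)C1 | intermediate
7 | tert-butyl (2R)-3-hydroxy-4-[(3S)-3-isopropenyl-6-oxoheptyl]-5-oxo-2-(prop-2-yn-1-yl)-2,5-dihydro-1H-pyrrole-1-carboxylate | O=C1N(C(=O)OC(C)(C)C)[C@H](CC#C)C(O)=C1CC[C@@H](CCC(C)=O)C(C)=C | intermediate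
8 | tert-butyl (2R)-3-bromo-4-[(3S)-3-isopropenyl-6-oxoheptyl]-5-oxo-2-(prop-2-yn-1-yl)-2,5-dihydro-1H-pyrrole-1-carboxylate | O=C1N(C(=O)OC(C)(C)C)[C@H](CC#C)C(Br)=C1CC[C@@H](CCC(C)=O)C(C)=C | intermediate
9 | (5R)-4-bromo-3-[(3S)-3-isopropenyl-6-oxoheptyl]-5-(prop-2-yn-1-yl)-1,5-dihydro-2H-pyrrol-2-one | O=C1N[C@H](CC#C)C(Br)=C1CC[C@@H](CCC(C)=O)C(C)=C | intermediate
10 | (5R)-4-bromo-3-[(3S)-3-isopropenyl-5-(2-methyl-1,3-dioxolan-2-yl)pentyl]-5-(prop-2-yn-1-yl)-1,5-dihydro-2H-pyrrol-2-one | O=C1N[C@H](CC#C)C(Br)=C1CC[C@@H](CCC2(C)OCCO2)C(C)=C | intermediate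
11 | N-trimethylsilyl derivative of 12 (N-silyl lactam) | O=C1N([Si](C)(C)C)[C@H](CC#C[Si](C)(C)C)C(Br)=C1CC[C@@H](CCC2(C)OCCO2)C(C)=C | intermediate
12 | (5R)-4-bromo-3-[(3S)-3-isopropenyl-5-(2-methyl-1,3-dioxolan-2-yl)pentyl]-5-[3-(trimethylsilyl)prop-2-yn-1-yl]-1,5-dihydro-2H-pyrrol-2-one | O=C1N[C@H](CC#C[Si](C)(C)C)C(Br)=C1CC[C@@H](CCC2(C)OCCO2)C(C)=C | intermediate
13 | (3R,5S)-4,4-dimethyl-5-[2-(2-methyl-1,3-dioxolan-2-yl)ethyl]-3-[3-(trimethylsilyl)prop-2-yn-1-yl]-2,3,4,5,6,7-hexahydro-1H-isoindol-1-one | CC1(CC[C@@H]2CCC3=C([C@@H](CC#C[Si](C)(C)C)NC3=O)C2(C)C)OCCO1 | intermediate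
14 | (3R,5S)-4,4-dimethyl-5-[2-(2-methyl-1,3-dioxolan-2-yl)ethyl]-3-(prop-2-yn-1-yl)-2,3,4,5,6,7-hexahydro-1H-isoindol-1-one | CC1(CC[C@@H]2CCC3=C([C@@H](CC#C)NC3=O)C2(C)C)OCCO1 | intermediate
15 | (E)-alkenyl(dimethyl)alane of 14 with N–AlMe2 (methyl on C8, aluminium on C7) | CC1(CC[C@@H]2CCC3=C([C@@H](C/C(C)=C/[Al](C)C)N([Al](C)C)C3=O)C2(C)C)OCCO1 | intermediate
16 | (3R,5S)-3-[(2E)-4-hydroxy-2-methylbut-2-en-1-yl]-4,4-dimethyl-5-[2-(2-methyl-1,3-dioxolan-2-yl)ethyl]-2,3,4,5,6,7-hexahydro-1H-isoindol-1-one | CC1(CC[C@@H]2CCC3=C([C@@H](C/C(C)=C/CO)NC3=O)C2(C)C)OCCO1 | intermediate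
17 | (3R,5S)-3-[(2E)-4-hydroxy-2-methylbut-2-en-1-yl]-4,4-dimethyl-5-(3-oxobutyl)-2,3,4,5,6,7-hexahydro-1H-isoindol-1-one | CC(=O)CC[C@@H]1CCC2=C([C@@H](C/C(C)=C/CO)NC2=O)C1(C)C | intermediate
18 | (3R,5S)-4,4-dimethyl-3-[(2E)-2-methyl-4-oxobut-2-en-1-yl]-5-(3-oxobutyl)-2,3,4,5,6,7-hexahydro-1H-isoindol-1-one | CC(=O)CC[C@@H]1CCC2=C([C@@H](C/C(C)=C/C=O)NC2=O)C1(C)C | intermediate
19 | macrocyclic aldol: target skeleton with C4 ketone and C6 hydroxyl (1S,10R,7E; both C6 epimers) | O=C1CC[C@@H]2CCC3=C([C@@H](C/C(C)=C/C(O)C1)NC3=O)C2(C)C | intermediate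
20 | 6-O-deacetylcespitulactam E and its C6 epimer (1R,10R,7E; C4 exo-methylene) | C=C1CC[C@@H]2CCC3=C([C@@H](C/C(C)=C/C(O)C1)NC3=O)C2(C)C | intermediate
21 | 6-oxo macrocycle (1R,10R,7E; C6 ketone, C4 exo-methylene) | C=C1CC[C@@H]2CCC3=C([C@@H](C/C(C)=C/C(=O)C1)NC3=O)C2(C)C | intermediate
22 | (1R,6S,10R,7E)-6-O-deacetylcespitulactam E | C=C1CC[C@@H]2CCC3=C([C@@H](C/C(C)=C/[C@@H](O)C1)NC3=O)C2(C)C | intermediate
23 | cespitulactam E (1R,6S,10R,7E) | C=C1CC[C@@H]2CCC3=C([C@@H](C/C(C)=C/[C@@H](OC(C)=O)C1)NC3=O)C2(C)C | target

**Step count and risks**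

Total: 16 steps. Longest linear sequence: 15 steps (3 → 23, steps 2–16; the limonene branch, steps 1 and 3–16, is equally long).

Most likely to fail:

First, step 8. The tertiary C15 radical may take up a second hydrogen atom (net hydrogenation of the isopropenyl group), or the alkene may isomerise, faster than the radical attacks the fully substituted, bromine-bearing C11; reductive loss of bromine without C–C bond formation is the other drain. The fallback sets out from 12 and comes back at 13 by a palladium-catalysed reductive Mizoroki–Heck cyclisation (Pd(OAc)2, PPh3, HCO2Na, Et4NCl, DMF, 80 °C). Palladium(0) inserts into the C11–Br bond and the alkenylpalladium adds 6-exo-trig across the isopropenyl group, forming the same C11–C15 bond and the quaternary centre. The resulting neopentyl-type alkylpalladium has no β-hydrogen and is captured by formate as hydride donor, which turns the former =CH2 into the second methyl group. This is the established Heck cyclisation with hydride capture, a two-electron route to the same ring, and no new compound arises on the way (F0).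

Second, step 12. Deprotonation may occur on the C3 side of the ketone or at the γ-position of the enal, the amide base may add to the aldehyde, and intermolecular aldol oligomerisation may compete with closure of the 12-membered ring. The fallback sets out from 17 and comes back at 19 by a Reformatsky-type closure with a regiodefined samarium enolate. LiHMDS and TMSCl (THF, −78 °C) give the tris-silylated kinetic enol ether F1 (terminal silyl enol ether, O-silyl allylic alcohol, N-silyl lactam). NBS in the same flask followed by dilute acid work-up gives the bromomethyl ketone F2. MnO2 oxidises the allylic alcohol to the bromo keto enal F3. SmI2 (THF, −78 °C, high dilution) then reduces the C–Br bond to a samarium(III) enolate fixed at C5, which adds to the aldehyde under non-basic conditions to give 19.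

Third, step 10. The aluminium amidate and the dioxolane oxygens may bind the zirconium and aluminium reagents and slow or misdirect the carbometalation, the Lewis acid may open the ketal, chelation may cause isomerisation to the Z-alkenylalane, and capture by formaldehyde may be incomplete. The fallback sets out from 14 and comes back at 16, which the acid treatment that ends step 10 converts into 17. The N,C-dianion of 14 (n-BuLi, 2.2 equiv, THF, −78 °C) is trapped with paraformaldehyde to give the propargylic alcohol F4. Alkoxide-directed trans-hydroalumination with Red-Al followed by iodine gives the (Z)-iodo allylic alcohol F5 (iodine on C8, cis to C6). Lithium dimethylcuprate then replaces iodine by methyl with retention to give the E-trisubstituted allylic alcohol 16.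

Further compounds
F0 | step 8 | none | none
F1 | step 12 | tris-silylated kinetic enol ether of 17 (terminal TMS enol ether, O-TMS allylic ether, N-TMS lactam) | C=C(O[Si](C)(C)C)CC[C@@H]1CCC2=C([C@@H](C/C(C)=C/CO[Si](C)(C)C)N([Si](C)(C)C)C2=O)C1(C)C
F2 | step 12 | (3R,5S)-5-(4-bromo-3-oxobutyl)-3-[(2E)-4-hydroxy-2-methylbut-2-en-1-yl]-4,4-dimethyl-2,3,4,5,6,7-hexahydro-1H-isoindol-1-one | O=C(CBr)CC[C@@H]1CCC2=C([C@@H](C/C(C)=C/CO)NC2=O)C1(C)C
F3 | step 12 | (3R,5S)-5-(4-bromo-3-oxobutyl)-4,4-dimethyl-3-[(2E)-2-methyl-4-oxobut-2-en-1-yl]-2,3,4,5,6,7-hexahydro-1H-isoindol-1-one | O=C(CBr)CC[C@@H]1CCC2=C([C@@H](C/C(C)=C/C=O)NC2=O)C1(C)C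
F4 | step 10 | (3R,5S)-3-(4-hydroxybut-2-yn-1-yl)-4,4-dimethyl-5-[2-(2-methyl-1,3-dioxolan-2-yl)ethyl]-2,3,4,5,6,7-hexahydro-1H-isoindol-1-one | CC1(CC[C@@H]2CCC3=C([C@@H](CC#CCO)NC3=O)C2(C)C)OCCO1
F5 | step 10 | (3R,5S)-3-[(2Z)-4-hydroxy-2-iodobut-2-en-1-yl]-4,4-dimethyl-5-[2-(2-methyl-1,3-dioxolan-2-yl)ethyl]-2,3,4,5,6,7-hexahydro-1H-isoindol-1-one | CC1(CC[C@@H]2CCC3=C([C@@H](C/C(I)=C/CO)NC3=O)C2(C)C)OCCO1
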